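**Retrosynthetic overview**
1. Target 24 ⇒ C2-symmetric hexaol 22. The extra C5–OH of ring B (the fully substituted ring) is added last by Teuber radical hydroxylation of one of two equivalent rings.
2. 22 ⇒ tetra-MOM diolide 19. Key step: both benzylic C–O bonds are made late by twofold radical C–H oxygenation to a diketone, then catalyst-controlled transfer hydrogenation sets the two carbinol centres. No diol protection is needed.
3. 19 ⇒ (S)-carbinols 14 + 15. Both ester C–O bonds are formed by Mitsunobu inversion, first between the two pieces, then as the 12-membered ring closure.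
4. 14, 15 ⇒ potassium salt 12 ⇒ lactone 11 ⇒ aryl bromide 7 + (S)-2-methyloxirane 8. The aryl–CH2 bond comes from a nickel-catalysed radical cross-electrophile coupling; 7 is built from 4-bromophenol.
5. Ring order: benzene ring (bought) → temporary δ-lactone (step 6, reopened in step 7) → 12-membered dilactone (step 13).

Assumption: the SMILES is read as the (R,R,R,R) isomer; ring A is the arene with one C–H, ring B the arene with three OH groups.

**Route**

Step 1
Reactants: 1 4-bromophenol
Product: 2 4-bromo-2,6-diiodophenol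
Conditions: I2 (1.05 equiv), 30% aq H2O2 (2 equiv), H2O, 50 °C
Reagents that add atoms: iodine, II
Why: Electrophilic aromatic iodination of a para-blocked phenol goes to both ortho positions, with H2O2 reoxidising iodide so that both iodine atoms of I2 are used.

Step 2
Reactants: 2 4-bromo-2,6-diiodophenol
Product: 3 5-bromo-1,3-diiodo-2-methoxybenzene
Conditions: MeI (1.5 equiv), K2CO3 (1.5 equiv), acetone, 56 °C
Reagents that add atoms: iodomethane, CI
Why: Williamson O-methylation of the acidic phenol installs the methoxy group that ends up between the two ring hydroxyls.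

Step 3
Reactants: 3 5-bromo-1,3-diiodo-2-methoxybenzene
Product: 4 5-bromo-2-methoxybenzene-1,3-diol
Conditions: CuI (10 mol%), 1,10-phenanthroline (20 mol%), KOH (6 equiv), DMSO/H2O 1:1, 90 °C; acidic work-up (2 M HCl)
Reagents that add atoms: potassium hydroxide, [K+].[OH-]
Why: Ullmann-type copper-catalysed hydroxylation replaces the two C–I bonds much faster than the C–Br bond, which is further deactivated once the ring carries phenoxide groups.

Step 4
Reactants: 4 5-bromo-2-methoxybenzene-1,3-diol
Product: 5 5-bromo-2-methoxy-1,3-bis(methoxymethoxy)benzene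
Conditions: MOMCl (2.5 equiv), iPr2NEt (3 equiv), CH2Cl2, 0 to 25 °C
Reagents that add atoms: chloromethyl methyl ether, COCCl
Why: O-alkylation of both phenols gives base-stable MOM acetals that also serve as ortho-directing groups for the next step.

Step 5
Reactants: 5 5-bromo-2-methoxy-1,3-bis(methoxymethoxy)benzene
Product: 7 methyl 6-bromo-3-methoxy-2,4-bis(methoxymethoxy)benzoate, via aryllithium 6 (not isolated)
Conditions: LiN(iPr)2 (1.1 equiv), THF, −78 °C, 30 min; then cannulate into ClCO2Me (3 equiv), THF, −78 °C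
Reagents that add atoms: methyl chloroformate, COC(=O)Cl
Why: Directed ortho-metalation occurs at the only type of ring C–H (flanked by OMOM and Br), and inverse quenching at −78 °C traps the aryllithium as the methyl ester before benzyne formation or halogen migration can compete.

Step 6
Reactants: 7 methyl 6-bromo-3-methoxy-2,4-bis(methoxymethoxy)benzoate; 8 (S)-2-methyloxirane
Product: 11 (3S)-7-methoxy-6,8-bis(methoxymethoxy)-3-methyl-3,4-dihydro-1H-isochromen-1-one, via iodohydrin 9 (not isolated), via hydroxy ester 10 (not isolated)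
Conditions: NiCl2·glyme (10 mol%), 2,2'-bipyridine (10 mol%), NaI (0.5 equiv), Et3N·HCl (1 equiv), Mn powder (2 equiv), 8 (2.5 equiv), DMPU, 25 °C; then NaH (0.2 equiv), THF, 0 °C
Reagents that add atoms: none
Why: In this nickel-catalysed reductive cross-electrophile coupling, iodide opens the epoxide at CH2 and the iodohydrin gives a primary β-hydroxyalkyl radical that is captured by the aryl–nickel species, so the aryl–CH2 bond forms in a radical step without touching the stereocentre of 8, and catalytic alkoxide then closes the carbinol onto the ortho ester to give a stable lactone.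

Step 7
Reactants: 11 (3S)-7-methoxy-6,8-bis(methoxymethoxy)-3-methyl-3,4-dihydro-1H-isochromen-1-one
Product: 12 potassium 6-[(2S)-2-hydroxypropyl]-3-methoxy-2,4-bis(methoxymethoxy)benzoate
Conditions: KOH (1.02 equiv), THF/H2O 3:1, 60 °C; evaporate, azeotrope with toluene, dry salt isolated and divided into two portions
Reagents that add atoms: potassium hydroxide, [K+].[OH-]
Why: Lactone saponification by acyl–oxygen cleavage leaves the C–O bond at the stereocentre untouched, and the hydroxy acid is kept as its dry potassium salt because the free acid would relactonise.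

Step 8
Reactants: 12 potassium 6-[(2S)-2-hydroxypropyl]-3-methoxy-2,4-bis(methoxymethoxy)benzoate
Product: 14 3-methoxy-2,4-bis(methoxymethoxy)-6-[(2S)-2-(triethylsilyloxy)propyl]benzoic acid, via silyl ester 13 (not isolated)
Conditions: Et3SiCl (2.5 equiv), imidazole (3 equiv), DMF, 0 °C; then aq citric acid (pH 4), THF, 0 °C
Reagents that add atoms: chlorotriethylsilane, CC[Si](Cl)(CC)CC
Why: Silylation of the salt at both oxygens followed by selective hydrolysis of the labile silyl ester gives the O-protected acid without passing through the free hydroxy acid.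

Step 9
Reactants: 12 potassium 6-[(2S)-2-hydroxypropyl]-3-methoxy-2,4-bis(methoxymethoxy)benzoate
Product: 15 prop-2-enyl 6-[(2S)-2-hydroxypropyl]-3-methoxy-2,4-bis(methoxymethoxy)benzoate
Conditions: allyl bromide (1.3 equiv), DMF, 0 to 25 °C
Reagents that add atoms: allyl bromide, C=CCBr
Why: SN2 alkylation of the carboxylate is chemoselective over the neutral secondary alcohol, and the di-ortho-substituted allyl ester is too hindered to relactonise under neutral conditions.

Step 10
Reactants: 14 3-methoxy-2,4-bis(methoxymethoxy)-6-[(2S)-2-(triethylsilyloxy)propyl]benzoic acid; 15 prop-2-enyl 6-[(2S)-2-hydroxypropyl]-3-methoxy-2,4-bis(methoxymethoxy)benzoate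
Product: 16 prop-2-enyl 3-methoxy-2,4-bis(methoxymethoxy)-6-[(2R)-2-({3-methoxy-2,4-bis(methoxymethoxy)-6-[(2S)-2-(triethylsilyloxy)propyl]benzoyl}oxy)propyl]benzoate
Conditions: PPh3 (1.5 equiv), DIAD (1.5 equiv), toluene, 0 to 25 °C
Reagents that add atoms: none
Why: Mitsunobu esterification suits di-ortho-substituted benzoic acids because the acid is the nucleophile, and it inverts the (S)-carbinol of 15 to the (R)-configured ester carbon of the target.

Step 11
Reactants: 16 the silyl-protected linear diester from step 10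
Product: 17 prop-2-enyl 6-[(2R)-2-({6-[(2S)-2-hydroxypropyl]-3-methoxy-2,4-bis(methoxymethoxy)benzoyl}oxy)propyl]-3-methoxy-2,4-bis(methoxymethoxy)benzoate
Conditions: HF·pyridine, pyridine, THF, 0 °C
Reagents that add atoms: none
Why: Buffered fluoride desilylation removes the secondary TES ether while the MOM acetals and both hindered esters stay intact.

Step 12
Reactants: 17 the hydroxy allyl ester from step 11
Product: 18 6-[(2R)-2-({6-[(2S)-2-hydroxypropyl]-3-methoxy-2,4-bis(methoxymethoxy)benzoyl}oxy)propyl]-3-methoxy-2,4-bis(methoxymethoxy)benzoic acid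
Conditions: Pd(PPh3)4 (5 mol%), morpholine (3 equiv), THF, 0 to 25 °C; citric acid work-up
Reagents that add atoms: none
Why: Tsuji–Trost deallylation frees the carboxylic acid under near-neutral conditions that leave the δ-hydroxy ester unit untouched.

Step 13
Reactants: 18 the seco acid from step 12
Product: 19 tetra-MOM diolide (12-membered head-to-tail cyclic diester of two 6-[(2R)-2-hydroxypropyl]-3-methoxy-2,4-bis(methoxymethoxy)benzoic acid units; C2-symmetric; both benzylic positions CH2)
Conditions: PPh3 (5 equiv), DIAD (5 equiv), toluene, 25 °C, slow addition of 18 (final 2 mM)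
Reagents that add atoms: none
Why: Mitsunobu macrolactonisation, the standard ring closure for 12- to 14-membered resorcylic lactones, inverts the second (S)-carbinol so that both ester carbons are now (R).

Step 14
Reactants: 19 tetra-MOM diolide
Product: 20 tetra-MOM diketone (19 with both benzylic CH2 groups oxidised to C=O; cyclic diester of two 6-[(2R)-2-hydroxypropanoyl]-3-methoxy-2,4-bis(methoxymethoxy)benzoic acid units)
Conditions: Rh2(cap)4 (dirhodium tetracaprolactamate, 2 mol%), t-BuOOH (70% in H2O, 12 equiv in portions), NaHCO3 (1 equiv), ClCH2CH2Cl, 40 °C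
Reagents that add atoms: tert-butyl hydroperoxide, CC(C)(C)OO
Why: In this radical benzylic C–H oxygenation, tert-butylperoxyl radicals abstract only the weakest C–H bonds (the two benzylic CH2 groups) and the benzylic radicals are trapped by oxygen-centred radicals and collapse to the aryl ketones, while the stronger, polarity-mismatched α-acyloxy C–H bonds and the MOM groups are spared so the (R)-centres are not touched.

Step 15
Reactants: 20 tetra-MOM diketone
Product: 21 tetraphenol diketone (cyclic diester of two 2,4-dihydroxy-6-[(2R)-2-hydroxypropanoyl]-3-methoxybenzoic acid units)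
Conditions: CF3CO2H/CH2Cl2/H2O 20:78:2, 0 to 25 °C
Reagents that add atoms: none
Why: Acidolysis of the four aryl MOM acetals is done at the robust diketone stage, before the acid-sensitive benzylic carbinols exist.

Step 16
Reactants: 21 tetraphenol diketone
Product: 22 hexaol (cyclic diester of two 6-[(1R,2R)-1,2-dihydroxypropyl]-2,4-dihydroxy-3-methoxybenzoic acid units linked through O-2 of each side chain; benzylic OH free; C2-symmetric 5-deoxy analogue of the target)
Conditions: RuCl[(S,S)-TsDPEN](p-cymene) (5 mol%), HCO2H/Et3N 5:2, DMF, 30 °C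
Reagents that add atoms: none
Why: Noyori–Ikariya asymmetric transfer hydrogenation with the (S,S)-catalyst gives the (R)-carbinol at each aryl ketone, which is also the Felkin–Anh (syn) outcome next to the (R)-acyloxy centre, and the weakly acidic medium avoids α-epimerisation, acyl migration and phthalide formation.

Step 17
Reactants: 22 hexaol
Product: 24 target CNP0086623.2, via hydroxyquinone 23 (not isolated)
Conditions: (KSO3)2NO (2.1 equiv), KH2PO4 buffer (pH 6), acetone/H2O, 0 °C; then Na2S2O4 (3 equiv), H2O, 0 °C
Reagents that add atoms: potassium nitrosodisulfonate, [K+].[K+].[O]N(S(=O)(=O)[O-])S(=O)(=O)[O-]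
Why: Teuber oxidation couples the phenoxyl radical with a second nitrosodisulfonate radical at C5 (the only free ring position) to give the hydroxy-p-quinone of one ring, which dithionite reduces to the 2,4,5-triol; because the two rings of 22 are equivalent either one gives 24, about 2 equivalents of oxidant favour the mono-product statistically, unreacted 22 is recycled and no stereocentre is touched.

**Compound list**
1 | 4-bromophenol | Oc1ccc(Br)cc1 | starting material
2 | 4-bromo-2,6-diiodophenol | Oc1c(I)cc(Br)cc1I | intermediate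
3 | 5-bromo-1,3-diiodo-2-methoxybenzene | COc1c(I)cc(Br)cc1I | intermediate
4 | 5-bromo-2-methoxybenzene-1,3-diol | COc1c(O)cc(Br)cc1O | intermediate
5 | 5-bromo-2-methoxy-1,3-bis(methoxymethoxy)benzene | COCOc1cc(Br)cc(OCOC)c1OC | intermediate
6 | [6-bromo-3-methoxy-2,4-bis(methoxymethoxy)phenyl]lithium | [Li]c1c(Br)cc(OCOC)c(OC)c1OCOC | intermediate
7 | methyl 6-bromo-3-methoxy-2,4-bis(methoxymethoxy)benzoate | COC(=O)c1c(Br)cc(OCOC)c(OC)c1OCOC | intermediate
8 | (S)-2-methyloxirane | C[C@H]1CO1 | starting material
9 | (2S)-1-iodopropan-2-ol | C[C@H](O)CI | intermediate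
10 | methyl 6-[(2S)-2-hydroxypropyl]-3-methoxy-2,4-bis(methoxymethoxy)benzoate | COC(=O)c1c(C[C@H](C)O)cc(OCOC)c(OC)c1OCOC | intermediate
11 | (3S)-7-methoxy-6,8-bis(methoxymethoxy)-3-methyl-3,4-dihydro-1H-isochromen-1-one | C[C@H]1Cc2cc(OCOC)c(OC)c(OCOC)c2C(=O)O1 | intermediate
12 | potassium 6-[(2S)-2-hydroxypropyl]-3-methoxy-2,4-bis(methoxymethoxy)benzoate | [K+].[O-]C(=O)c1c(C[C@H](C)O)cc(OCOC)c(OC)c1OCOC | intermediate
13 | triethylsilyl 3-methoxy-2,4-bis(methoxymethoxy)-6-[(2S)-2-(triethylsilyloxy)propyl]benzoate | CC[Si](CC)(CC)OC(=O)c1c(C[C@H](C)O[Si](CC)(CC)CC)cc(OCOC)c(OC)c1OCOC | intermediate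
14 | 3-methoxy-2,4-bis(methoxymethoxy)-6-[(2S)-2-(triethylsilyloxy)propyl]benzoic acid | OC(=O)c1c(C[C@H](C)O[Si](CC)(CC)CC)cc(OCOC)c(OC)c1OCOC | intermediate
15 | prop-2-enyl 6-[(2S)-2-hydroxypropyl]-3-methoxy-2,4-bis(methoxymethoxy)benzoate | C=CCOC(=O)c1c(C[C@H](C)O)cc(OCOC)c(OC)c1OCOC | intermediate
16 | prop-2-enyl 3-methoxy-2,4-bis(methoxymethoxy)-6-[(2R)-2-({3-methoxy-2,4-bis(methoxymethoxy)-6-[(2S)-2-(triethylsilyloxy)propyl]benzoyl}oxy)propyl]benzoate | C=CCOC(=O)c1c(C[C@@H](C)OC(=O)c2c(C[C@H](C)O[Si](CC)(CC)CC)cc(OCOC)c(OC)c2OCOC)cc(OCOC)c(OC)c1OCOC | intermediate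
17 | prop-2-enyl 6-[(2R)-2-({6-[(2S)-2-hydroxypropyl]-3-methoxy-2,4-bis(methoxymethoxy)benzoyl}oxy)propyl]-3-methoxy-2,4-bis(methoxymethoxy)benzoate | C=CCOC(=O)c1c(C[C@@H](C)OC(=O)c2c(C[C@H](C)O)cc(OCOC)c(OC)c2OCOC)cc(OCOC)c(OC)c1OCOC | intermediate
18 | 6-[(2R)-2-({6-[(2S)-2-hydroxypropyl]-3-methoxy-2,4-bis(methoxymethoxy)benzoyl}oxy)propyl]-3-methoxy-2,4-bis(methoxymethoxy)benzoic acid | OC(=O)c1c(C[C@@H](C)OC(=O)c2c(C[C@H](C)O)cc(OCOC)c(OC)c2OCOC)cc(OCOC)c(OC)c1OCOC | intermediate
19 | tetra-MOM diolide: 12-membered head-to-tail cyclic diester of two 6-[(2R)-2-hydroxypropyl]-3-methoxy-2,4-bis(methoxymethoxy)benzoic acid units | COc1c(OCOC)cc2c(c1OCOC)C(=O)O[C@H](C)Cc1cc(OCOC)c(OC)c(OCOC)c1C(=O)O[C@H](C)C2 | intermediate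
20 | tetra-MOM diketone: 19 with both benzylic CH2 groups as C=O | COc1c(OCOC)cc2c(c1OCOC)C(=O)O[C@H](C)C(=O)c1cc(OCOC)c(OC)c(OCOC)c1C(=O)O[C@H](C)C2=O | intermediate
21 | tetraphenol diketone: cyclic diester of two 2,4-dihydroxy-6-[(2R)-2-hydroxypropanoyl]-3-methoxybenzoic acid units | COc1c(O)cc2c(c1O)C(=O)O[C@H](C)C(=O)c1cc(O)c(OC)c(O)c1C(=O)O[C@H](C)C2=O | intermediate
22 | hexaol: cyclic diester of two 6-[(1R,2R)-1,2-dihydroxypropyl]-2,4-dihydroxy-3-methoxybenzoic acid units through O-2 of each side chain (all four centres R) | COc1c(O)cc2c(c1O)C(=O)O[C@H](C)[C@H](O)c1cc(O)c(OC)c(O)c1C(=O)O[C@H](C)[C@@H]2O | intermediate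
23 | hydroxyquinone: 22 with one arene oxidised to a 5-hydroxy-6-methoxy-1,4-benzoquinone ring (lactone carbonyl on C2 and side chain on C3 of that ring) | COc1c(O)cc2c(c1O)C(=O)O[C@H](C)[C@H](O)C1=C(C(=O)O[C@H](C)[C@@H]2O)C(=O)C(OC)=C(O)C1=O | intermediate
24 | CNP0086623.2, the (R,R,R,R) dilactone with ring A (2,4-dihydroxy-3-methoxy) and ring B (2,4,5-trihydroxy-3-methoxy) | COc1c(O)cc2c(c1O)C(=O)O[C@H](C)[C@H](O)c1c(O)c(O)c(OC)c(O)c1C(=O)O[C@H](C)[C@@H]2O | target

**Summary**
Total step count: 17. Longest linear sequence: 16 steps (steps 1–7, then 8 or 9, then 10–17; 14 and 15 both come from the potassium salt 12).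

The three steps most likely to fail:

Step 14 (key step): the benzylic CH2 groups are deactivated by the ortho ester and the neighbouring acyloxy carbon, so the second oxidation may stall or oxidant may be lost on the MOM groups. Fallback by halogenation and Kornblum oxidation: it sets out from 19, where NBS (2.2 equiv), AIBN and K2CO3 in PhCF3 at 80 °C under light give the bis(benzylic bromide) F1 (configuration at CHBr is irrelevant), and DMSO/NaHCO3 at 80 °C then converts both C–Br groups into ketones, coming back to the route at 20.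

Step 13: the 12-membered ring contains two ortho-phenylene units, and the activated carbinol can eliminate or be intercepted by the neighbouring ester carbonyl. Fallback by intramolecular carboxylate SN2 alkylation: it sets out from 17, where MsCl/Et3N in CH2Cl2 at 0 °C gives the mesylate F2 with retention, Pd(PPh3)4/morpholine frees the seco acid mesylate F3, and Cs2CO3 in DMF at 60 °C and 2 mM closes the ring by SN2 with inversion, coming back to the route at 19.

Step 16: two hindered ketones must be reduced, and the new carbinols sit next to an ortho ester (phthalide formation) and a vicinal ester (acyl migration). Fallback by substrate-controlled reduction before deprotection: it sets out from 20, where NaBH4/CeCl3·7H2O in MeOH/THF at −78 °C (Felkin–Anh, syn) gives the tetra-MOM diol F4 with (R)-carbinols, and ZnBr2/n-PrSH in CH2Cl2 at 0 °C removes the four MOM groups, coming back to the route at 22.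

**Further compounds**
F1 | step 14 | bis(benzylic bromide) of 19 (CHBr centres undefined) | COc1c(OCOC)cc2c(c1OCOC)C(=O)O[C@H](C)C(Br)c1cc(OCOC)c(OC)c(OCOC)c1C(=O)O[C@H](C)C2Br
F2 | step 13 | mesylate of 17 (2S-methanesulfonyloxy) | C=CCOC(=O)c1c(C[C@@H](C)OC(=O)c2c(C[C@H](C)OS(C)(=O)=O)cc(OCOC)c(OC)c2OCOC)cc(OCOC)c(OC)c1OCOC
F3 | step 13 | seco acid mesylate | OC(=O)c1c(C[C@@H](C)OC(=O)c2c(C[C@H](C)OS(C)(=O)=O)cc(OCOC)c(OC)c2OCOC)cc(OCOC)c(OC)c1OCOC
F4 | step 16 | tetra-MOM diol (all four centres R) | COc1c(OCOC)cc2c(c1OCOC)C(=O)O[C@H](C)[C@H](O)c1cc(OCOC)c(OC)c(OCOC)c1C(=O)O[C@H](C)[C@@H]2O
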